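Percent of the substrate charged was the unit of my bench note on ash.

all flasks: substrate 0.21 M

| flask | reagent | free catalyst | remark | time |
|---|---|---|---|---|
| ash | 1.1 equiv | 9.3 mol% | the very flask that is asked about, followed so far |  |
| birch | 1.1 equiv | 19 mol% | run made earlier |  |
| flask | 1.10 equiv | 9.3 mol% |  | 10 d |

- ash (time / d: substrate / %, target / %): 0.625: 45.4, 46.1; 1.25: 29.6, 61.6; 2.00: 22.9, 68.1; 3.00: 17.2, 73.8; 4.00: 12.6, 78.4; 5.00: 10.1, 80.7
- birch (time / d: substrate / %, target / %): 0.625: 21.5, 60.6; 0.833: 16.0, 65.8; 1.25: 11.9, 71.1; 2.08: 3.8, 78.4; 3.00: 0.5, 82.9; 5.00: 0, 88.9; 8.00: 0, 94.0

(scatter of a reading: 0.5 percentage points)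

1. part of the substrate that has reacted at 10 d
2. share of the unused reagent that is free and not bound as idle adduct, at 10 d

- what was read earlier has a scatter of 0.5 percentage points, one standard deviation
- the earlier runs do not show how much of reagent is bound; that part of a forecast is a guess

In ash at 5.00 d, the substrate and target readings fell short of the charge by 9.20%, close to the catalyst loading of 9.3 mol%. In birch at 0.625 d, the gap read 17.9% against 19 mol%. So I took it that catalyst sat on substrate, out of sight, as a resting state. I also took each turnover to use one substrate and one reagent.

I named 119% the reagent ceiling: reagent equivalents plus catalyst loading, on those two assumptions the most substrate that this charge lets react. The ash ceiling stood above the full charge, so I added no reagent and left ash closed and stirred. I expected the part of the substrate reacted in ash to approach full conversion. While the catalyst still held its substrate, that meant 19.3% of the substrate charged as unused reagent. I could not tell how much of that was bound.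

The forecast gave 98% reacted and 80% of the unused reagent free, reasoning “so most reagent is free”.

Ash gave 99.0% reacted and 2.03% of the unused reagent free at 10 d.

    substrate + free catalyst → catalyst intermediate A (k = 0.00520 /M/s)
    reagent + catalyst intermediate A → catalyst intermediate B (k = 0.00220 /M/s)
    catalyst intermediate B → by-product + catalyst intermediate C (k = 4.30 × 10⁻⁴ /s)
    catalyst intermediate C → free catalyst + target (k = 4.20 × 10⁻⁴ /s)
    reagent + by-product ⇌ idle adduct, settled at all times (K = 320 /M)

The part reacted in ash stayed below the ceiling, and idle adduct stood at 18.9% of the substrate charged, against the 19.3% I had reckoned as unused reagent. The neighbour flask with 0.440 equiv of reagent had a ceiling of 53.3%. The part reacted there reached 50.1%, short by 3.2 percentage points, and its idle adduct stood at 3.08% of the substrate charged. Reagent was the limiting reagent in that neighbour flask, its unbound part down to 0.276% of its charge, with 49.9% of the substrate unreacted.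

The data are calculated with made-up constants.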